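**Two exits.** A one-step world has one rate and one product. These flasks have a fork: the open intermediate leaves either as target or, with capture agent, as trapped intermediate.

| setting | south-west | flask |
|---|---|---|
| substrate | 0.050 M | 0.050 M |
| reagent | 0.033 M | 0.0650 M |
| capture agent | 0.050 M | 0.0500 M |
| catalyst | 38 µM | 38 µM |
| remark | run made earlier |  |
| time |  | 80 min |

south-west run (percent of the substrate charged)

| time / min | target / % | trapped intermediate / % |
|---|---|---|
| 1.33 | 0.2 | 0 |
| 3.00 | 2.0 | 1.2 |
| 6.00 | 5.3 | 3.4 |
| 15.0 | 15.4 | 8.1 |

(readings scatter by 0.5 percentage points)



* target present at 80 min, in percent of the substrate charged
* trapped intermediate present at 80 min, in percent of the substrate charged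
* open intermediate present at 80 min, in percent of the substrate charged
* substrate present at 80 min, in percent of the substrate charged
* concentration of reagent at 80 min, in M

**Exit ratio.** My own reading takes the exit to target as proportional to [reagent] and the exit to capture as proportional to [capture agent]. The exit ratio, target rate over capture rate, is then a constant times [reagent]/[capture agent]. Target over trapped intermediate at the last south-west reading, times charged [capture agent] over charged [reagent], gives 2.88, the selectivity factor, a reading that carries the scatter. The new charge starts the exit ratio at 3.74.

**The forecast.** It gives target 59.5%, trapped intermediate 27.5%, open intermediate 0.5%, substrate 12% and [reagent] 0.021 M, noting that “the order in substrate and reagent is poorly defined”.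

**The correction.** My reckoning keeps the forecast's sum of target and trapped intermediate, 87.0%, and corrects the ratio. The starting ratio splits that sum into target 68.7% and trapped intermediate for the rest. Taking one reagent per target and one capture agent per trapped intermediate, the ratio ends near 2.16, and the mean of the two is 2.95. That gives target 65.0%, more than the forecast, trapped intermediate 22.0% and [reagent] 0.0325 M.

**The flask.** At 80 min it holds target 64.5%, trapped intermediate 22.0%, open intermediate 4.83%, substrate 8.67% and [reagent] 0.0327 M.

    substrate + catalyst ⇌ catalyst + open intermediate (K = 0.655, k = 3830 /M/min)
    reagent + catalyst + open intermediate → catalyst + target (k = 33800 /M²/min)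
    open intermediate + capture agent → trapped intermediate (k = 0.464 /M/min)

**Capture exit.** The flask's product ratio is 2.93, below the starting exit ratio, and the factor applied to the start and end amounts averages 3.08. The capture exit and the reading at 80 min are, acting together, a part of why target stands at 64.5% in this flask: without the capture step it gives 75.7%, and read at 800 min it gives 73.8%. In the neighbour flask with 0.20 M of capture agent, the factor gives a mean exit ratio of 0.830, and that flask holds target 43.0% against trapped intermediate 54.0%, a ratio of 0.796.

The data come from a simulation for an exercise; noise was put on by code.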